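The blue run was where I began, because it and the ochre run differ only in reagent, and both were read at 8.00 h.

in all of them: substrate 0.17 M

| flask | reagent | remark | time |
|---|---|---|---|
| blue | 1.2 M | run made earlier |  |
| ochre | 2 M | run made earlier |  |
| Wednesday's | 1.40 M |  | 8.0 h |
| Friday's | 0.850 M |  | 8.0 h |
| Thursday's | 1.10 M |  | 8.0 h |

| run | time / h | substrate / % | side product A / % | intermediate / % | target / % |
|---|---|---|---|---|---|
| blue | 2.00 | 84.5 | 3.6 | 7.5 | 1.6 |
| blue | 4.00 | 72.5 | 6.3 | 8.7 | 5.7 |
| blue | 6.00 | 61.0 | 11.3 | 9.1 | 8.9 |
| blue | 8.00 | 51.2 | 13.9 | 8.7 | 12.4 |
| ochre | 2.00 | 77.4 | 3.4 | 12.5 | 3.8 |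
| ochre | 4.00 | 58.4 | 9.9 | 14.3 | 8.5 |
| ochre | 6.00 | 44.0 | 16.4 | 12.1 | 13.7 |
| ochre | 8.00 | 34.0 | 21.2 | 10.5 | 16.0 |

(each reading ± 0.5 percentage points)

1. which of these there is most of at the end, counted by the substrate in it, Wednesday's (side product A / intermediate / target / substrate)
2. which of these there is most of at the end, counted by the substrate in it, Friday's (side product A / intermediate / target / substrate)
3. which of these there is most of at the end, counted by the substrate in it, Thursday's (side product A / intermediate / target / substrate)
4. final amount of the leader among these, as a percentage of the substrate charged, in Wednesday's
5. final amount of the leader among these, as a percentage of the substrate charged, in Friday's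
6. final amount of the leader among these, as a percentage of the substrate charged, in Thursday's

- in percentages every species weighs as the substrate in it: one side product B counts as two
- what was read earlier has a scatter of 0.5 percentage points, one standard deviation
- steps under discussion: substrate + reagent -> intermediate + released group; intermediate <-> target; intermediate <-> isomer of the product; intermediate -> side product A; substrate + intermediate -> side product B
- a reading of intermediate is of its free form alone

Reagent stood in excess over substrate in both runs, so I went to logarithms and counted powers of ten. The common logarithm of the fraction of substrate left, sign changed and divided by the reagent charge c, gave 0.242 M⁻¹ for blue and 0.234 M⁻¹ for ochre. I carried their mean, 0.238 M⁻¹: D, the decades of substrate lost by that time per molar of reagent charged.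

I then bracketed Friday's, the flask with the least reagent. At one end, reagent stayed at its charge, the pseudo-first-order limit, and the fraction left was ten to the power minus D times c, or 62.7%. At the other end, I took the whole substrate charge off the reagent from the first moment, which gave 68.9%. The first step takes one reagent per substrate, so the reagent in Friday's had to stand between those two levels. But D carries the scatter of the readings and also holds substrate lost to side product B, a step that takes no reagent, so the two figures are estimates and not bounds, and I expected the real flask near them. I committed to the first end, because D already carried what blue had lost, at most 0.0830 M of reagent. That gave me 46.4% for Wednesday's and 54.7% for Thursday's. Substrate still led side product A in ochre, which had more reagent than any asked flask.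

The forecast said “All three runs should still be led by unreacted substrate” and gave 46.8%, 62% and 54.5% for Wednesday's, Friday's and Thursday's. On Friday's it differs from my figure by 0.70 percentage points.

Substrate led each flask, ending at 46.9% in Wednesday's, 63.0% in Friday's and 55.1% in Thursday's.

    substrate + reagent → intermediate + released group (k = 1.80 × 10⁻⁵ M⁻¹ s⁻¹)
    intermediate ⇌ target (K = 3.30, k = 6.40 × 10⁻⁵ s⁻¹)
    intermediate ⇌ isomer of the product (K = 2.10, k = 3.30 × 10⁻⁵ s⁻¹)
    intermediate → side product A (k = 6.60 × 10⁻⁵ s⁻¹)
    substrate + intermediate → side product B (k = 1.30 × 10⁻⁴ M⁻¹ s⁻¹)

At the end of Thursday's, the first step used substrate 11 times as fast as the step to side product B. Thursday's own ending gives D as 0.236 M⁻¹. With 0.44 M of reagent, the carried D gives 78.6%, and that neighbouring flask ended with 78.7% of its substrate.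

Readings and results stem from a simulated flask for an exercise, and the scatter is random.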